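You have no rate constants for this flask, so you read its clocks off the two earlier runs.

| flask | free monomer | transfer agent | initiator | remark | time |
|---|---|---|---|---|---|
| south | 0.50 M (fed, over 30 min) | 0.0075 M | 10 mol% | run made earlier; the fed solution adds 0.25 times the starting volume |  |
| south-east | 0.50 M (fed, over 30 min) | 0.011 M | 10 mol% | run made earlier; the fed solution adds 0.25 times the starting volume |  |
| flask | 0.50 M (fed, over 30 min) | 0.0150 M | 10 mol% | the fed solution adds 0.25 times the starting volume | 40 h |

- south (time / h: monomer in chains / %, free monomer / %): 5.00: 64, 30; 10.0: 74, 17; 15.0: 79, 15; 20.0: 83, 11; 25.0: 82, 10; 30.0: 83, 11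
- south-east (time / h: monomer in chains / %, free monomer / %): 1.50: 28, 69; 5.00: 66, 35; 10.0: 77, 20; 15.0: 80, 16; 20.0: 81, 13; 25.0: 79, 10; 30.0: 83, 15

(scatter of a reading: 2 percentage points)

- every charge counts on the volume at the start, and the solution that is fed holds the whole dose
- the average divides the monomer in chains by the number of chains begun, living and dead together
- the analysis behind the earlier runs scatters by 2 percentage points, standard deviation
- the earlier runs do not show the number of chains; that part of a forecast is a guess

1. average number of monomer units in a chain (chains begun, living or dead) at 40 h
2. part of the free monomer that has reacted at 40 h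

The first rung is the feed, 30 min. Next comes free monomer in the south-east run, which falls from 69% at 1.50 h to 35% at 5.00 h: a half-life, as read, of 3.57 h, longer than the feed. On the last rung, from 20.0 h on, monomer in chains lies between 79% and 83% in both runs, with a scatter of 2 percentage points. The asked time is twice that, so you expect the plateau.

Raising c(transfer agent) from 0.0075 M to 0.011 M took the plateau, as read, from 82.7% to 81.0%, so I carry the mean of 81.8% to this flask, and from the free monomer left, a conversion of 88.3%.

Now follow one molecule of initiator. The runs show no chain count, so this is my assumption: each molecule of initiator charged is spent and begins one chain, and transfer agent begins none. The loading stands on free monomer, so c(initiator) is 0.0500 M, more than c(transfer agent). That gives 8.18, the number I carry: the yield per initiator, monomer in chains over initiator spent.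

The forecast puts conversion at 88% but the chain length at 25, against my 8.18, on this ground: “I take the initiator as 10 mol% relative to the transfer agent”.

The flask gives 8.08 and 86.0%, so the forecast's conversion stands and its chain length is 3.09 times too high.

    free monomer + initiator → living end + monomer in chains (k = 2.30 L mol⁻¹ h⁻¹)
    free monomer + living end → monomer in chains + living end, rate k2*[living end]*[free monomer] (k = 26.0 L mol⁻¹ h⁻¹)
    living end + transfer agent → dead chain (kL = 16.0 L mol⁻¹ h⁻¹)
    2 living end → dead end A (k = 15.0 L mol⁻¹ h⁻¹)
    living end + free monomer → dead end B (k = 1.90 L mol⁻¹ h⁻¹)

The yield per initiator, 8.18 before the result, comes to 8.08 from the flask's own 80.8% in chains. On the neighbour with 4 mol% of initiator, 41.3% in chains and 0% initiator left, it gives 10.3 against the simulated 10.3. This flask is at rest: initiator is down to 0.043% of its charge, and ten times the time leaves the chain length at 8.09, conversion at 86.1% and free monomer at 13.9%, while transfer agent slips from 35.6% to 35.4% of its charge.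

All runs are simulated for an exercise, and the scatter is random.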